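## Retrosynthetic overview

1. Iriomoteolide 3a (39) ⇒ global desilylation of 38, whose C18=C19 E-alkene comes from a late Julia–Kocienski olefination of macrocyclic aldehyde 36 with sulfone 15. The skipped diene is added only after all metathesis steps.
2. The 15-membered lactone ⇒ ring-closing metathesis at C5=C6 of diene ester 33.
3. 33 ⇒ Yamaguchi esterification of the 14-OH with acid 6, after cross-metathesis at C9=C10 between vinyl epoxide 30 and the C2-symmetric diene 12 (from L-tartrate).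
4. 30 ⇒ (S)-5-(hydroxymethyl)butyrolactone 16: trans-methylation sets C17, Brown allylation sets C14, Sharpless epoxidation sets C11/C12; C15 comes from the chiral pool.
5. Ring order: the epoxide is formed first (step 20), the macrolactone last (step 25).

Assumption: natural-product numbering is used for positions (C1 = lactone carbonyl, C14 = lactone carbinol, C23 = terminal methyl), and bought reagents (metathesis catalysts, the allylborane, the tetrazole thiol) are not numbered.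

Abbreviations: TBS = tert-butyldimethylsilyl, Tr = triphenylmethyl.

## Fragment 1: acid 6 (C1–C5)

Step 1
Reactants: 1 (3R)-5-methoxy-3-methyl-5-oxopentanoic acid
Product: 3 (4R)-4-methyltetrahydro-2H-pyran-2-one, via hydroxy ester 2 (not isolated)
Conditions: BH3·SMe2, THF, 0 °C → rt; H2O quench; then TsOH·H2O (cat.), toluene, 80 °C
Reagents that add atoms: none
Why: Chemoselective borane reduction of the free acid in the presence of the methyl ester, then acid-catalysed lactonisation of the δ-hydroxy ester; the stereocentre is not touched.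

Step 2
Reactants: 3 (4R)-4-methyltetrahydro-2H-pyran-2-one
Product: 4 (4R)-4-methyltetrahydro-2H-pyran-2-ol (anomer mixture)
Conditions: i-Bu2AlH (1.05 equiv), CH2Cl2, −78 °C; aq. potassium sodium tartrate
Reagents that add atoms: none
Why: Partial lactone reduction stops at the lactol because the tetrahedral aluminium hemiacetal is stable at −78 °C.

Step 3
Reactants: 4 (4R)-4-methyltetrahydro-2H-pyran-2-ol
Product: 5 (3S)-3-methylhex-5-en-1-ol
Conditions: Ph3PCH3Br (2.5 equiv), KOtBu (2.4 equiv), THF, 0 °C → rt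
Reagents that add atoms: methyltriphenylphosphonium bromide, C[P+](c1ccccc1)(c1ccccc1)c1ccccc1.[Br-]
Why: Wittig methylenation of the open hydroxy-aldehyde form of the lactol gives the terminal alkene.

Step 4
Reactants: 5 (3S)-3-methylhex-5-en-1-ol
Product: 6 (3S)-3-methylhex-5-enoic acid
Conditions: TEMPO (0.2 equiv), PhI(OAc)2 (2.2 equiv), MeCN/H2O 1:1, rt
Reagents that add atoms: water, O
Why: Oxoammonium (TEMPO) oxidation takes the primary alcohol through the aldehyde hydrate to the acid and leaves the terminal alkene alone.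

## Fragment 2: diene 12 (C6–C9)

Step 5
Reactants: 7 dimethyl (4R,5R)-2,2-dimethyl-1,3-dioxolane-4,5-dicarboxylate
Product: 8 [(4S,5S)-2,2-dimethyl-1,3-dioxolane-4,5-diyl]dimethanol
Conditions: LiAlH4, THF, 0 °C → reflux
Reagents that add atoms: none
Why: Hydride reduction of both esters; the acetal and the two tartrate-derived stereocentres are untouched.

Step 6
Reactants: 8 [(4S,5S)-2,2-dimethyl-1,3-dioxolane-4,5-diyl]dimethanol
Product: 10 (4S,5S)-4,5-diethenyl-2,2-dimethyl-1,3-dioxolane, via dialdehyde 9 (not isolated)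
Conditions: (COCl)2, DMSO, CH2Cl2, −78 °C; Et3N; then Ph3P=CH2 (from Ph3PCH3Br/KOtBu, THF, 6 equiv), −78 °C → rt
Reagents that add atoms: methyltriphenylphosphonium bromide, C[P+](c1ccccc1)(c1ccccc1)c1ccccc1.[Br-]
Why: Swern oxidation followed by in-flask double Wittig methylenation traps the hydrate-prone dialdehyde before its α-alkoxy centres can epimerise.

Step 7
Reactants: 10 (4S,5S)-4,5-diethenyl-2,2-dimethyl-1,3-dioxolane
Product: 11 (3S,4S)-hexa-1,5-diene-3,4-diol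
Conditions: Dowex 50W (H+ form), MeOH/H2O, 50 °C
Reagents that add atoms: none
Why: Acid-catalysed acetal hydrolysis frees the C2-symmetric diol.

Step 8
Reactants: 11 (3S,4S)-hexa-1,5-diene-3,4-diol
Product: 12 (3S,4S)-3,4-bis(TBS-oxy)hexa-1,5-diene
Conditions: TBSOTf (2.5 equiv), 2,6-lutidine (4 equiv), CH2Cl2, 0 °C
Reagents that add atoms: tert-butyldimethylsilyl triflate, CC(C)(C)[Si](C)(C)OS(=O)(=O)C(F)(F)F
Why: Silyl triflate silylation protects both hindered secondary allylic alcohols.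

## Fragment 3: sulfone 15 (C19–C23)

Step 9
Reactants: 13 (3E)-pent-3-en-1-ol
Product: 14 5-[(3E)-pent-3-en-1-ylsulfanyl]-1-phenyl-1H-tetrazole
Conditions: 1-phenyl-1H-tetrazole-5-thiol, PPh3, DIAD, THF, 0 °C → rt
Reagents that add atoms: 1-phenyl-1H-tetrazole-5-thiol, Sc1nnnn1-c1ccccc1
Why: Mitsunobu thioetherification of the primary alcohol with the acidic thiol; the alkene geometry is untouched.

Step 10
Reactants: 14 5-[(3E)-pent-3-en-1-ylsulfanyl]-1-phenyl-1H-tetrazole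
Product: 15 5-[(3E)-pent-3-en-1-ylsulfonyl]-1-phenyl-1H-tetrazole
Conditions: 30% H2O2, (NH4)6Mo7O24·4H2O (cat.), EtOH, 0 °C → rt
Reagents that add atoms: hydrogen peroxide, OO
Why: Molybdate-catalysed sulfide-to-sulfone oxidation spares the unactivated disubstituted alkene.

## Fragment 4: vinyl epoxide 30 (C10–C18)

Step 11
Reactants: 16 (5S)-5-(hydroxymethyl)dihydrofuran-2(3H)-one
Product: 17 (5S)-5-[(trityloxy)methyl]dihydrofuran-2(3H)-one
Conditions: TrCl (1.2 equiv), pyridine, DMAP (cat.), rt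
Reagents that add atoms: trityl chloride, ClC(c1ccccc1)(c1ccccc1)c1ccccc1
Why: Tritylation of the primary alcohol installs the bulky group that steers the next alkylation.

Step 12
Reactants: 17 (5S)-5-[(trityloxy)methyl]dihydrofuran-2(3H)-one
Product: 19 (3R,5S)-3-methyl-5-[(trityloxy)methyl]dihydrofuran-2(3H)-one, via lithium enolate 18 (not isolated)
Conditions: LiN(i-Pr)2 (1.1 equiv), THF, −78 °C; MeI (3 equiv), −78 → −40 °C
Reagents that add atoms: iodomethane, CI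
Why: Lactone enolate alkylation in which MeI approaches anti to the C5 trityloxymethyl group, giving the 3,5-trans lactone and so the 17R centre (minor cis isomer removed by chromatography).

Step 13
Reactants: 19 (3R,5S)-3-methyl-5-[(trityloxy)methyl]dihydrofuran-2(3H)-one
Product: 20 (2R,4S)-2-methyl-5-(trityloxy)pentane-1,4-diol
Conditions: LiAlH4, THF, 0 °C
Reagents that add atoms: none
Why: Hydride reduction of the lactone to the 1,4-diol without touching either stereocentre.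

Step 14
Reactants: 20 (2R,4S)-2-methyl-5-(trityloxy)pentane-1,4-diol
Product: 21 (2R,4S)-1,4-bis(TBS-oxy)-2-methyl-5-(trityloxy)pentane
Conditions: TBSCl (3 equiv), imidazole (6 equiv), DMF, 40 °C
Reagents that add atoms: tert-butyldimethylsilyl chloride, CC(C)(C)[Si](C)(C)Cl
Why: Imidazole-promoted silylation protects the primary (O18) and secondary (O15) alcohols.

Step 15
Reactants: 21 (2R,4S)-1,4-bis(TBS-oxy)-2-methyl-5-(trityloxy)pentane
Product: 22 (2S,4R)-2,5-bis(TBS-oxy)-4-methylpentan-1-ol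
Conditions: H2 (1 atm), Pd(OH)2/C, EtOAc, rt
Reagents that add atoms: none
Why: Hydrogenolysis of the trityl C–O bond under neutral conditions leaves both silyl ethers intact (no alkene is present yet).

Step 16
Reactants: 22 (2S,4R)-2,5-bis(TBS-oxy)-4-methylpentan-1-ol
Product: 23 (2S,4R)-2,5-bis(TBS-oxy)-4-methylpentanal
Conditions: Dess–Martin periodinane (1.3 equiv), NaHCO3, CH2Cl2, 0 °C → rt; used crude
Reagents that add atoms: none
Why: Buffered Dess–Martin oxidation gives the α-silyloxy aldehyde without epimerisation.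

Step 17
Reactants: 23 (2S,4R)-2,5-bis(TBS-oxy)-4-methylpentanal
Product: 25 (4S,5S,7R)-5,8-bis(TBS-oxy)-7-methyloct-1-en-4-ol, via borinate ester 24 (not isolated)
Conditions: (−)-Ipc2B(allyl) (from (+)-α-pinene, 1.3 equiv), Et2O, −78 °C; then 3 M NaOH, 30% H2O2, 0 °C → rt
Reagents that add atoms: B-allyldiisopinocampheylborane, C=CCB([C@@H]1C[C@@H]2C[C@H]([C@H]1C)C2(C)C)[C@@H]1C[C@@H]2C[C@H]([C@H]1C)C2(C)C
Why: Brown allylboration through a closed chair transition state delivers allyl to the Si face of the aldehyde under reagent control, setting 14S syn to the 15-silyloxy group.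

Step 18
Reactants: 25 (4S,5S,7R)-5,8-bis(TBS-oxy)-7-methyloct-1-en-4-ol
Product: 26 (2E,5S,6S,8R)-6,9-bis(TBS-oxy)-5-hydroxy-8-methylnon-2-enal
Conditions: crotonaldehyde (5 equiv), second-generation Hoveyda–Grubbs catalyst RuCl2(H2IMes)(=CH-C6H4-2-O-i-Pr) (5 mol%), CH2Cl2, 40 °C
Reagents that add atoms: (E)-crotonaldehyde, C/C=C/C=O
Why: Cross-metathesis of a terminal alkene with an excess of an electron-poor partner is selective and gives the E-enal.

Step 19
Reactants: 26 (2E,5S,6S,8R)-6,9-bis(TBS-oxy)-5-hydroxy-8-methylnon-2-enal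
Product: 27 (2E,5S,6S,8R)-6,9-bis(TBS-oxy)-8-methylnon-2-ene-1,5-diol
Conditions: NaBH4, CeCl3·7H2O, MeOH, −20 °C
Reagents that add atoms: none
Why: Luche reduction gives clean 1,2-reduction of the enal to the E-allylic alcohol.

Step 20
Reactants: 27 (2E,5S,6S,8R)-6,9-bis(TBS-oxy)-8-methylnon-2-ene-1,5-diol
Product: 28 (2S,3S,5R)-3,6-bis(TBS-oxy)-1-[(2S,3S)-3-(hydroxymethyl)oxiran-2-yl]-5-methylhexan-2-ol
Conditions: Ti(O-i-Pr)4 (0.5 equiv), L-(+)-diethyl tartrate (0.6 equiv), t-BuOOH (2 equiv), 4 Å sieves, CH2Cl2, −20 °C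
Reagents that add atoms: tert-butyl hydroperoxide, CC(C)(C)OO
Why: Sharpless asymmetric epoxidation with L-(+)-tartrate gives the (2S,3S)-epoxy alcohol from an E-allylic alcohol, which sets 11S and 12S under reagent control.

Step 21
Reactants: 28 (2S,3S,5R)-3,6-bis(TBS-oxy)-1-[(2S,3S)-3-(hydroxymethyl)oxiran-2-yl]-5-methylhexan-2-ol
Product: 29 (2R,3S)-3-[(2S,3S,5R)-3,6-bis(TBS-oxy)-2-hydroxy-5-methylhexyl]oxirane-2-carbaldehyde
Conditions: TEMPO (0.1 equiv), PhI(OAc)2 (1.2 equiv), CH2Cl2, rt; used crude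
Reagents that add atoms: none
Why: Oxoammonium (TEMPO) oxidation is selective for the primary over the secondary alcohol and mild enough for the epoxide.

Step 22
Reactants: 29 (2R,3S)-3-[(2S,3S,5R)-3,6-bis(TBS-oxy)-2-hydroxy-5-methylhexyl]oxirane-2-carbaldehyde
Product: 30 (2S,3S,5R)-3,6-bis(TBS-oxy)-1-[(2S,3S)-3-ethenyloxiran-2-yl]-5-methylhexan-2-ol
Conditions: Ph3PCH3Br (3 equiv), KN(SiMe3)2 (2.8 equiv), THF, −78 → 0 °C; Et3N-washed silica
Reagents that add atoms: methyltriphenylphosphonium bromide, C[P+](c1ccccc1)(c1ccccc1)c1ccccc1.[Br-]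
Why: Wittig methylenation of the epoxy aldehyde at low temperature gives the vinyl epoxide, and keeping the phosphonium salt in excess over base avoids an alkoxide that could trigger silyl migration.

## Assembly and endgame

Step 23
Reactants: 30 (2S,3S,5R)-3,6-bis(TBS-oxy)-1-[(2S,3S)-3-ethenyloxiran-2-yl]-5-methylhexan-2-ol; 12 (3S,4S)-3,4-bis(TBS-oxy)hexa-1,5-diene (4 equiv)
Product: 31 (2S,3S,5R)-3,6-bis(TBS-oxy)-1-{(2S,3S)-3-[(1E,3S,4S)-3,4-bis(TBS-oxy)hexa-1,5-dien-1-yl]oxiran-2-yl}-5-methylhexan-2-ol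
Conditions: second-generation Hoveyda–Grubbs catalyst RuCl2(H2IMes)(=CH-C6H4-2-O-i-Pr) (10 mol%), CH2Cl2, 40 °C; excess 12 recovered
Reagents that add atoms: none
Why: Cross-metathesis in which a fourfold excess of the C2-symmetric diene (either vinyl group gives the same product) suppresses double reaction and forms the E C9=C10 alkene.

Step 24
Reactants: 31 (C6–C18 alcohol with free 14-OH); 6 (3S)-3-methylhex-5-enoic acid (1.5 equiv)
Product: 33 14-O-[(3S)-3-methylhex-5-enoyl] ester of 31, via mixed anhydride 32 (not isolated)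
Conditions: 6, 2,4,6-Cl3C6H2COCl, Et3N, THF, rt; then 31, DMAP, toluene, rt
Reagents that add atoms: none
Why: Yamaguchi esterification through the mixed anhydride acylates the hindered 14-OH with retention, in a basic medium that the acid-sensitive hydroxy vinyl epoxide tolerates.

Step 25
Reactants: 33 14-O-[(3S)-3-methylhex-5-enoyl] ester of 31
Product: 34 (3S,5E,7S,8S,9E,11S,12S,14S)-7,8-bis(TBS-oxy)-14-[(1S,3R)-1,4-bis(TBS-oxy)-3-methylbutyl]-11,12-epoxy-3-methyltetradeca-5,9-dien-14-olide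
Conditions: second-generation Grubbs catalyst RuCl2(H2IMes)(PCy3)(=CHPh) (15 mol%), CH2Cl2 (1 mM), reflux
Reagents that add atoms: none
Why: Ring-closing metathesis at high dilution, in which the catalyst loads on the unhindered C5 alkene and closes onto the C6 vinyl group to give the 15-membered lactone with the thermodynamically preferred E C5=C6 bond.

Step 26
Reactants: 34 tetrakis-TBS macrolactone
Product: 35 (3S,5E,7S,8S,9E,11S,12S,14S)-7,8-bis(TBS-oxy)-14-[(1S,3R)-1-(TBS-oxy)-4-hydroxy-3-methylbutyl]-11,12-epoxy-3-methyltetradeca-5,9-dien-14-olide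
Conditions: HF·pyridine, excess pyridine, THF, 0 °C
Reagents that add atoms: none
Why: Selective desilylation, because buffered HF·pyridine cleaves the unhindered primary silyl ether much faster than the three secondary ones.

Step 27
Reactants: 35 macrolactone 18-ol
Product: 36 (3S,5E,7S,8S,9E,11S,12S,14S)-7,8-bis(TBS-oxy)-14-[(1S,3R)-1-(TBS-oxy)-3-methyl-4-oxobutyl]-11,12-epoxy-3-methyltetradeca-5,9-dien-14-olide
Conditions: Dess–Martin periodinane, NaHCO3, CH2Cl2, 0 °C; used at once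
Reagents that add atoms: none
Why: Dess–Martin oxidation gives the α-methyl aldehyde under non-acidic conditions that do not epimerise C17.

Step 28
Reactants: 36 macrolactone 18-aldehyde; 15 5-[(3E)-pent-3-en-1-ylsulfonyl]-1-phenyl-1H-tetrazole (1.6 equiv)
Product: 38 7,8,15-tris-O-TBS iriomoteolide 3a, via potassium sulfonyl carbanion 37 (not isolated)
Conditions: 15, KN(SiMe3)2 (1.5 equiv), DME, −60 °C, 30 min; then 36, −60 °C → rt
Reagents that add atoms: none
Why: Julia–Kocienski olefination, in which the pre-formed sulfonyl anion adds to the α-branched aldehyde and Smiles rearrangement with loss of SO2 gives the E C18=C19 alkene.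

Step 29
Reactants: 38 7,8,15-tris-O-TBS iriomoteolide 3a
Product: 39 iriomoteolide 3a
Conditions: Bu4NF/AcOH (1:1, 6 equiv), THF, 0 °C → rt
Reagents that add atoms: none
Why: Fluoride desilylation, buffered with acetic acid to prevent acyl migration and epoxide opening, removes the three secondary silyl ethers.

## Compound list

1 | (3R)-5-methoxy-3-methyl-5-oxopentanoic acid (methyl hydrogen (R)-3-methylglutarate) | OC(=O)C[C@@H](C)CC(=O)OC | starting material
2 | methyl (3R)-5-hydroxy-3-methylpentanoate | OCC[C@@H](C)CC(=O)OC | intermediate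
3 | (4R)-4-methyltetrahydro-2H-pyran-2-one | O=C1C[C@H](C)CCO1 | intermediate
4 | (4R)-4-methyltetrahydro-2H-pyran-2-ol (anomer mixture) | OC1C[C@H](C)CCO1 | intermediate
5 | (3S)-3-methylhex-5-en-1-ol | C=CC[C@H](C)CCO | intermediate
6 | (3S)-3-methylhex-5-enoic acid | C=CC[C@H](C)CC(=O)O | intermediate
7 | dimethyl (4R,5R)-2,2-dimethyl-1,3-dioxolane-4,5-dicarboxylate (dimethyl 2,3-O-isopropylidene-L-tartrate) | COC(=O)[C@@H]1OC(C)(C)O[C@H]1C(=O)OC | starting material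
8 | [(4S,5S)-2,2-dimethyl-1,3-dioxolane-4,5-diyl]dimethanol | OC[C@@H]1OC(C)(C)O[C@H]1CO | intermediate
9 | (4R,5R)-2,2-dimethyl-1,3-dioxolane-4,5-dicarbaldehyde | O=C[C@@H]1OC(C)(C)O[C@H]1C=O | intermediate
10 | (4S,5S)-4,5-diethenyl-2,2-dimethyl-1,3-dioxolane | C=C[C@@H]1OC(C)(C)O[C@H]1C=C | intermediate
11 | (3S,4S)-hexa-1,5-diene-3,4-diol | C=C[C@H](O)[C@@H](O)C=C | intermediate
12 | (3S,4S)-3,4-bis(TBS-oxy)hexa-1,5-diene | C=C[C@H](O[Si](C)(C)C(C)(C)C)[C@@H](O[Si](C)(C)C(C)(C)C)C=C | intermediate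
13 | (3E)-pent-3-en-1-ol | C/C=C/CCO | starting material
14 | 5-[(3E)-pent-3-en-1-ylsulfanyl]-1-phenyl-1H-tetrazole | C/C=C/CCSc1nnnn1-c1ccccc1 | intermediate
15 | 5-[(3E)-pent-3-en-1-ylsulfonyl]-1-phenyl-1H-tetrazole | C/C=C/CCS(=O)(=O)c1nnnn1-c1ccccc1 | intermediate
16 | (5S)-5-(hydroxymethyl)dihydrofuran-2(3H)-one | O=C1CC[C@@H](CO)O1 | starting material
17 | (5S)-5-[(trityloxy)methyl]dihydrofuran-2(3H)-one | O=C1CC[C@@H](COC(c2ccccc2)(c2ccccc2)c2ccccc2)O1 | intermediate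
18 | lithium enolate of 17 | [Li]OC1=CC[C@@H](COC(c2ccccc2)(c2ccccc2)c2ccccc2)O1 | intermediate
19 | (3R,5S)-3-methyl-5-[(trityloxy)methyl]dihydrofuran-2(3H)-one (3,5-trans) | O=C1[C@H](C)C[C@@H](COC(c2ccccc2)(c2ccccc2)c2ccccc2)O1 | intermediate
20 | (2R,4S)-2-methyl-5-(trityloxy)pentane-1,4-diol | OC[C@H](C)C[C@H](O)COC(c1ccccc1)(c1ccccc1)c1ccccc1 | intermediate
21 | (2R,4S)-1,4-bis(TBS-oxy)-2-methyl-5-(trityloxy)pentane | CC(C)(C)[Si](C)(C)OC[C@H](C)C[C@H](O[Si](C)(C)C(C)(C)C)COC(c1ccccc1)(c1ccccc1)c1ccccc1 | intermediate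
22 | (2S,4R)-2,5-bis(TBS-oxy)-4-methylpentan-1-ol | CC(C)(C)[Si](C)(C)OC[C@H](C)C[C@H](O[Si](C)(C)C(C)(C)C)CO | intermediate
23 | (2S,4R)-2,5-bis(TBS-oxy)-4-methylpentanal | CC(C)(C)[Si](C)(C)OC[C@H](C)C[C@H](O[Si](C)(C)C(C)(C)C)C=O | intermediate
24 | O-(diisopinocampheylboryl) derivative (borinate ester) of 25 | CC(C)(C)[Si](C)(C)OC[C@H](C)C[C@H](O[Si](C)(C)C(C)(C)C)[C@H](CC=C)OB([C@@H]1C[C@@H]2C[C@H]([C@H]1C)C2(C)C)[C@@H]1C[C@@H]2C[C@H]([C@H]1C)C2(C)C | intermediate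
25 | (4S,5S,7R)-5,8-bis(TBS-oxy)-7-methyloct-1-en-4-ol | CC(C)(C)[Si](C)(C)OC[C@H](C)C[C@H](O[Si](C)(C)C(C)(C)C)[C@@H](O)CC=C | intermediate
26 | (2E,5S,6S,8R)-6,9-bis(TBS-oxy)-5-hydroxy-8-methylnon-2-enal | CC(C)(C)[Si](C)(C)OC[C@H](C)C[C@H](O[Si](C)(C)C(C)(C)C)[C@@H](O)C/C=C/C=O | intermediate
27 | (2E,5S,6S,8R)-6,9-bis(TBS-oxy)-8-methylnon-2-ene-1,5-diol | CC(C)(C)[Si](C)(C)OC[C@H](C)C[C@H](O[Si](C)(C)C(C)(C)C)[C@@H](O)C/C=C/CO | intermediate
28 | (2S,3S,5R)-3,6-bis(TBS-oxy)-1-[(2S,3S)-3-(hydroxymethyl)oxiran-2-yl]-5-methylhexan-2-ol | CC(C)(C)[Si](C)(C)OC[C@H](C)C[C@H](O[Si](C)(C)C(C)(C)C)[C@@H](O)C[C@@H]1O[C@H]1CO | intermediate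
29 | (2R,3S)-3-[(2S,3S,5R)-3,6-bis(TBS-oxy)-2-hydroxy-5-methylhexyl]oxirane-2-carbaldehyde | CC(C)(C)[Si](C)(C)OC[C@H](C)C[C@H](O[Si](C)(C)C(C)(C)C)[C@@H](O)C[C@@H]1O[C@H]1C=O | intermediate
30 | (2S,3S,5R)-3,6-bis(TBS-oxy)-1-[(2S,3S)-3-ethenyloxiran-2-yl]-5-methylhexan-2-ol | CC(C)(C)[Si](C)(C)OC[C@H](C)C[C@H](O[Si](C)(C)C(C)(C)C)[C@@H](O)C[C@@H]1O[C@H]1C=C | intermediate
31 | (2S,3S,5R)-3,6-bis(TBS-oxy)-1-{(2S,3S)-3-[(1E,3S,4S)-3,4-bis(TBS-oxy)hexa-1,5-dien-1-yl]oxiran-2-yl}-5-methylhexan-2-ol (C6–C18, free 14-OH) | CC(C)(C)[Si](C)(C)OC[C@H](C)C[C@H](O[Si](C)(C)C(C)(C)C)[C@@H](O)C[C@@H]1O[C@H]1/C=C/[C@H](O[Si](C)(C)C(C)(C)C)[C@@H](O[Si](C)(C)C(C)(C)C)C=C | intermediate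
32 | (3S)-3-methylhex-5-enoic 2,4,6-trichlorobenzoic anhydride | C=CC[C@H](C)CC(=O)OC(=O)c1c(Cl)cc(Cl)cc1Cl | intermediate
33 | 14-O-[(3S)-3-methylhex-5-enoyl] ester of 31 (ring-closing metathesis precursor) | CC(C)(C)[Si](C)(C)OC[C@H](C)C[C@H](O[Si](C)(C)C(C)(C)C)[C@H](C[C@@H]1O[C@H]1/C=C/[C@H](O[Si](C)(C)C(C)(C)C)[C@@H](O[Si](C)(C)C(C)(C)C)C=C)OC(=O)C[C@@H](C)CC=C | intermediate
34 | (3S,5E,7S,8S,9E,11S,12S,14S)-7,8-bis(TBS-oxy)-14-[(1S,3R)-1,4-bis(TBS-oxy)-3-methylbutyl]-11,12-epoxy-3-methyltetradeca-5,9-dien-14-olide | CC(C)(C)[Si](C)(C)OC[C@H](C)C[C@H](O[Si](C)(C)C(C)(C)C)[C@@H]1C[C@@H]2O[C@H]2/C=C/[C@H](O[Si](C)(C)C(C)(C)C)[C@@H](O[Si](C)(C)C(C)(C)C)/C=C/C[C@H](C)CC(=O)O1 | intermediate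
35 | 18-hydroxy analogue of 34 (primary TBS removed) | OC[C@H](C)C[C@H](O[Si](C)(C)C(C)(C)C)[C@@H]1C[C@@H]2O[C@H]2/C=C/[C@H](O[Si](C)(C)C(C)(C)C)[C@@H](O[Si](C)(C)C(C)(C)C)/C=C/C[C@H](C)CC(=O)O1 | intermediate
36 | 18-aldehyde: 14-[(1S,3R)-1-(TBS-oxy)-3-methyl-4-oxobutyl] macrolactone | O=C[C@H](C)C[C@H](O[Si](C)(C)C(C)(C)C)[C@@H]1C[C@@H]2O[C@H]2/C=C/[C@H](O[Si](C)(C)C(C)(C)C)[C@@H](O[Si](C)(C)C(C)(C)C)/C=C/C[C@H](C)CC(=O)O1 | intermediate
37 | potassium salt of the α-sulfonyl carbanion of 15 | C/C=C/C[CH-]S(=O)(=O)c1nnnn1-c1ccccc1.[K+] | intermediate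
38 | 7,8,15-tris-O-TBS iriomoteolide 3a | C/C=C/C/C=C/[C@H](C)C[C@H](O[Si](C)(C)C(C)(C)C)[C@@H]1C[C@@H]2O[C@H]2/C=C/[C@H](O[Si](C)(C)C(C)(C)C)[C@@H](O[Si](C)(C)C(C)(C)C)/C=C/C[C@H](C)CC(=O)O1 | intermediate
39 | iriomoteolide 3a: (3S,5E,7S,8S,9E,11S,12S,14S)-11,12-epoxy-7,8-dihydroxy-14-[(1S,3R,4E,7E)-1-hydroxy-3-methylnona-4,7-dien-1-yl]-3-methyltetradeca-5,9-dien-14-olide | C/C=C/C/C=C/[C@H](C)C[C@H](O)[C@@H]1C[C@@H]2O[C@H]2/C=C/[C@H](O)[C@@H](O)/C=C/C[C@H](C)CC(=O)O1 | target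

## Count and risks

Total step count: 29. Longest linear sequence: 19 steps (16 → 39, steps 11–29); the other 10 steps build 6, 12 and 15 in parallel.

Three steps most likely to fail:

Step 17 (Brown allylation). The reagent has to override the Felkin preference of the α-silyloxy aldehyde, so the diastereomer ratio may be low. The fallback sets out from 23 and comes back at 25, using substrate control followed by inversion. Allyltrimethylsilane with BF3·OEt2 (CH2Cl2, −78 °C) follows the Felkin–Anh model and gives the anti alcohol (4R,5S,7R)-5,8-bis(TBS-oxy)-7-methyloct-1-en-4-ol F1. Mitsunobu inversion with 4-nitrobenzoic acid, PPh3 and DIAD gives (4S,5S,7R)-5,8-bis(TBS-oxy)-7-methyloct-1-en-4-yl 4-nitrobenzoate F2, and cold methanolysis (K2CO3, MeOH, 0 °C) gives 25.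

Step 23 (cross-metathesis of the vinyl epoxide with the hindered bis-silyloxy diene). Both alkenes are sluggish and the vinyl epoxide may dimerise or decompose. The fallback sets out from 30 (with 6 and 12) and comes back at 34, reversing the order of the two metathesis events. Yamaguchi esterification of 30 with 6 (through 32) gives the 14-O-[(3S)-3-methylhex-5-enoyl] ester of 30 F3. Cross-metathesis of F3 with excess 12 takes place at the unhindered C5 terminal alkene, not at the vinyl epoxide, and gives the open-chain (5E)-C5=C6 diene ester F4. Ring-closing metathesis of F4 between the vinyl epoxide and the C8 vinyl group then forms C9=C10 intramolecularly and gives 34.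

Step 25 (ring-closing metathesis). It may give E/Z mixtures at C5=C6, oligomers, or attack on the C9=C10 alkene. The fallback sets out from 31 (with 6) and comes back at 34, closing the ring by macrolactonisation instead. Cross-metathesis of 31 with excess 6 (second-generation Hoveyda–Grubbs catalyst, CH2Cl2, 40 °C) builds the E C5=C6 alkene in the open chain and gives the 14-hydroxy seco acid F5. Yamaguchi activation (2,4,6-Cl3C6H2COCl, Et3N, THF) gives the mixed anhydride of the seco acid F6, which is added slowly to DMAP in toluene at high dilution to close the lactone at O14 and give 34.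

Further compounds
F1 | step 17 | (4R,5S,7R)-5,8-bis(TBS-oxy)-7-methyloct-1-en-4-ol | CC(C)(C)[Si](C)(C)OC[C@H](C)C[C@H](O[Si](C)(C)C(C)(C)C)[C@H](O)CC=C
F2 | step 17 | (4S,5S,7R)-5,8-bis(TBS-oxy)-7-methyloct-1-en-4-yl 4-nitrobenzoate | CC(C)(C)[Si](C)(C)OC[C@H](C)C[C@H](O[Si](C)(C)C(C)(C)C)[C@H](CC=C)OC(=O)c1ccc(cc1)[N+](=O)[O-]
F3 | step 23 | 14-O-[(3S)-3-methylhex-5-enoyl] ester of 30 | CC(C)(C)[Si](C)(C)OC[C@H](C)C[C@H](O[Si](C)(C)C(C)(C)C)[C@H](C[C@@H]1O[C@H]1C=C)OC(=O)C[C@@H](C)CC=C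
F4 | step 23 | open-chain (5E)-diene ester from cross-metathesis of F3 with 12 (vinyl epoxide and C8 vinyl group free) | CC(C)(C)[Si](C)(C)OC[C@H](C)C[C@H](O[Si](C)(C)C(C)(C)C)[C@H](C[C@@H]1O[C@H]1C=C)OC(=O)C[C@@H](C)C/C=C/[C@H](O[Si](C)(C)C(C)(C)C)[C@@H](O[Si](C)(C)C(C)(C)C)C=C
F5 | step 25 | 14-hydroxy seco acid (C1–C18, 5E,9E, 7,8,15,18-tetrakis-O-TBS) | CC(C)(C)[Si](C)(C)OC[C@H](C)C[C@H](O[Si](C)(C)C(C)(C)C)[C@@H](O)C[C@@H]1O[C@H]1/C=C/[C@H](O[Si](C)(C)C(C)(C)C)[C@@H](O[Si](C)(C)C(C)(C)C)/C=C/C[C@H](C)CC(=O)O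
F6 | step 25 | 2,4,6-trichlorobenzoic mixed anhydride of F5 | CC(C)(C)[Si](C)(C)OC[C@H](C)C[C@H](O[Si](C)(C)C(C)(C)C)[C@@H](O)C[C@@H]1O[C@H]1/C=C/[C@H](O[Si](C)(C)C(C)(C)C)[C@@H](O[Si](C)(C)C(C)(C)C)/C=C/C[C@H](C)CC(=O)OC(=O)c1c(Cl)cc(Cl)cc1Cl
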